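The whole ring is cut at C6–C7 (cembrane numbering) and the C19H2=C8–C7H(OH)–C6H2 segment of the 14-membered carbocycle is read as alkenyl + carbonyl + alkyl: C7 is carbon monoxide. One operation, hydroboration of the C4 vinyl group and carbonylative B-alkyl Suzuki–Miyaura macrocyclisation onto the C8 enol triflate, closes the ring at C6–C7 and creates the α-methylene ketone, which a CBS reduction converts into the C7 carbinol. The seco precursor is the finished oxane ring (C1, C3, C4 set; C1 bought as (R)-α-terpineol, C3/C4 from one epoxidation–6-endo etherification) bearing the vinyl group and an (E)-alkenyl chain that ends in the enol triflate of a methyl ketone.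

Key step: step 10

Remark: atom numbers follow the cembrane skeleton (C1 = oxane CH bearing C15(CH3)2–O; C3 = CHOAc; C4 = O–C(CH3); C5–C6 = CH2CH2; C7 = CHOH; C8 = C(=C19H2); C11=C12 = (E)-alkene), and (R)-(+)-α-terpineol of high enantiomeric purity is taken as commercial.

Step 1
Reactants: 1 (R)-(+)-α-terpineol
Product: 2 trimethyl({2-[(1R)-4-methylcyclohex-3-en-1-yl]propan-2-yl}oxy)silane
Conditions: Me3SiCl, imidazole, DMF, rt
Reagents that add atoms: chlorotrimethylsilane, C[Si](C)(C)Cl
Why: Silyl ether formation masks the tertiary alcohol so that no lactol forms in step 2 and no oxa-Michael addition or O-phosphorylation interferes in steps 3 to 5, and the bought C1 stereocentre is untouched.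

Step 2
Reactants: 2 trimethyl({2-[(1R)-4-methylcyclohex-3-en-1-yl]propan-2-yl}oxy)silane
Product: 4 (3R)-6-oxo-3-{2-[(trimethylsilyl)oxy]propan-2-yl}heptanal, via ozonide 3 (not isolated)
Conditions: O3, CH2Cl2, −78 °C; then PPh3, −78 °C → rt
Reagents that add atoms: ozone, [O-][O+]=O
Why: Ozonolysis with reductive work-up cleaves the only C=C bond and should give the C3 aldehyde and the C12 methyl ketone, with C1 not epimerisable because it is β to both carbonyl groups.

Step 3
Reactants: 4 (3R)-6-oxo-3-{2-[(trimethylsilyl)oxy]propan-2-yl}heptanal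
Product: 5 (2E,5R)-2-methyl-8-oxo-5-{2-[(trimethylsilyl)oxy]propan-2-yl}non-2-enal
Conditions: Ph3P=C(CH3)CHO (1.2 equiv), toluene, 90 °C
Reagents that add atoms: 2-(triphenylphosphoranylidene)propanal, CC(C=O)=P(c1ccccc1)(c1ccccc1)c1ccccc1
Why: Wittig olefination with a stabilised ylide should react only at the aldehyde and is (E)-selective, which fixes the C3=C4 geometry needed for the later epoxide.

Step 4
Reactants: 5 (2E,5R)-2-methyl-8-oxo-5-{2-[(trimethylsilyl)oxy]propan-2-yl}non-2-enal
Product: 6 (5R,7E)-8-methyl-5-{2-[(trimethylsilyl)oxy]propan-2-yl}deca-7,9-dien-2-one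
Conditions: Ph3PCH3Br, KN(SiMe3)2, THF, 0 °C; then 5 (1.05 equiv ylide), −78 → 0 °C
Reagents that add atoms: methyltriphenylphosphonium bromide, C[P+](c1ccccc1)(c1ccccc1)c1ccccc1.[Br-]
Why: Wittig methylenation with the non-stabilised ylide at low temperature should be selective for the conjugated aldehyde over the methyl ketone and gives the 2-methyl-1,3-diene whose vinyl group later directs the ether closure.

Step 5
Reactants: 6 (5R,7E)-8-methyl-5-{2-[(trimethylsilyl)oxy]propan-2-yl}deca-7,9-dien-2-one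
Product: 8 (5R,7E)-8-methyl-5-{2-[(trimethylsilyl)oxy]propan-2-yl}deca-7,9-dien-1-yne, via enol phosphate 7 (not isolated)
Conditions: LiN(iPr)2 (1.1 equiv), THF, −78 °C; ClP(O)(OEt)2; then LiN(iPr)2 (2.3 equiv), −78 → 0 °C; H2O
Reagents that add atoms: none
Why: Negishi's enol phosphate route to alkynes (kinetic deprotonation at CH3, O-phosphorylation, double elimination) should turn the methyl ketone into the terminal C12≡C11 alkyne before any epoxide or free hydroxyl is present.

Step 6
Reactants: 8 (5R,7E)-8-methyl-5-{2-[(trimethylsilyl)oxy]propan-2-yl}deca-7,9-dien-1-yne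
Product: 10 (2S,3R,5R)-5-(but-3-yn-1-yl)-2-ethenyl-2,6,6-trimethyloxan-3-ol, via vinyl epoxide 9 (not isolated)
Conditions: D-fructose-derived Shi ketone (30 mol %), Oxone (2KHSO5·KHSO4·K2SO4), K2CO3, Bu4NHSO4, Na2B4O7 buffer, MeCN/CH2(OMe)2/H2O, 0 °C; extraction; then CSA (10 mol %), CH2Cl2/MeOH 20:1, 0 °C
Reagents that add atoms: potassium peroxymonosulfate (active oxidant of Oxone), [K+].[O-]S(=O)(=O)OO
Why: Shi asymmetric epoxidation should attack only the electron-rich trisubstituted C3=C4 bond of the diene from the face fixed by the D-fructose-derived dioxirane (3R,4R), and the acid-catalysed Nicolaou-type 6-endo opening of the vinyl epoxide by the C15 oxygen then occurs at the tertiary allylic C4 with inversion, so that C3 (R) is set by the reagent and C4 (S) by the stereospecific ring closure.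

Step 7
Reactants: 10 (2S,3R,5R)-5-(but-3-yn-1-yl)-2-ethenyl-2,6,6-trimethyloxan-3-ol
Product: 12 (5E)-8-[(3R,5R,6S)-6-ethenyl-5-hydroxy-2,2,6-trimethyloxan-3-yl]-6-methyloct-5-en-2-one, via alkenylalane 11 (not isolated)
Conditions: Me3Al (3 equiv), Cp2ZrCl2 (20 mol %), H2O (cat.), CH2Cl2, −20 °C; evaporation; then methyl vinyl ketone, CuBr·SMe2 (10 mol %), THF, −30 → 0 °C; aq. KNaC4H4O6
Reagents that add atoms: trimethylaluminium, C[Al](C)C; methyl vinyl ketone (but-3-en-2-one), C=CC(C)=O
Why: Zirconium-catalysed Negishi carboalumination adds CH3–Al syn across the terminal alkyne, which fixes the (E)-C11=C12 geometry, and the alkenylalane should then add in conjugate fashion to methyl vinyl ketone (copper-catalysed 1,4-addition of alkenylalanes) while the hydroxyl is carried as its aluminium alkoxide.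

Step 8
Reactants: 12 (5E)-8-[(3R,5R,6S)-6-ethenyl-5-hydroxy-2,2,6-trimethyloxan-3-yl]-6-methyloct-5-en-2-one
Product: 13 (2S,3R,5R)-2-ethenyl-2,6,6-trimethyl-5-[(3E)-3-methyl-7-oxooct-3-en-1-yl]oxan-3-yl acetate
Conditions: Ac2O, pyridine, DMAP (cat.), CH2Cl2, rt
Reagents that add atoms: acetic anhydride, CC(=O)OC(C)=O
Why: DMAP-catalysed acylation of the hindered secondary C3 alcohol installs the acetate of the target at a point after which no strongly nucleophilic or hydridic reagent is used.

Step 9
Reactants: 13 (2S,3R,5R)-2-ethenyl-2,6,6-trimethyl-5-[(3E)-3-methyl-7-oxooct-3-en-1-yl]oxan-3-yl acetate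
Product: 14 (5E)-8-[(3R,5R,6S)-5-acetoxy-6-ethenyl-2,2,6-trimethyloxan-3-yl]-6-methylocta-1,5-dien-2-yl trifluoromethanesulfonate
Conditions: LiN(SiMe3)2 (1.1 equiv), THF, −78 °C; then PhNTf2, −78 → 0 °C
Reagents that add atoms: N-phenylbis(trifluoromethanesulfonimide), O=S(=O)(N(c1ccccc1)S(=O)(=O)C(F)(F)F)C(F)(F)F
Why: Kinetic enolisation of the methyl ketone on its CH3 side by the bulky amide at −78 °C, expected to be faster than deprotonation of the hindered acetate, followed by O-sulfonylation should give the terminal enol triflate (regioselective enol triflate formation).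

Step 10
Reactants: 14 (5E)-8-[(3R,5R,6S)-5-acetoxy-6-ethenyl-2,2,6-trimethyloxan-3-yl]-6-methylocta-1,5-dien-2-yl trifluoromethanesulfonate
Product: 16 (1R,3R,4S,11E)-3-acetoxy-4,15-epoxycembra-8(19),11-dien-7-one (14-membered α-methylene ketone bridged by the oxane), via alkylborane 15 (not isolated)
Conditions: 9-BBN (1.3 equiv), THF, 0 °C → rt; then syringe-pump addition (10 h) to PdCl2(dppf) (10 mol %), AsPh3 (20 mol %), K3PO4, KBr, CO (1 atm), THF/DMF, 55 °C, final 2 mM
Reagents that add atoms: carbon monoxide, [C-]#[O+]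
Why: 9-BBN should add anti-Markovnikov only to the monosubstituted C5=C6 vinyl group (the enol triflate and the trisubstituted C11=C12 alkene react far more slowly) to give the C6 alkylborane; zerovalent palladium then inserts into the C8–OTf bond, CO inserts to give the acyl(alkenyl)palladium species, and base-assisted boron-to-palladium transfer of C6 with reductive elimination forms the C6–C7 bond. The closest known reactions are the Suzuki–Miyaura carbonylative coupling of 9-alkyl-9-BBN reagents with alkenyl halides (inter- and intramolecular), B-alkyl Suzuki macrocyclisations and carbonylative Stille macrocyclisations. The 14-membered ring is closed head-to-tail by this C(sp3)–C(acyl) reductive elimination from a 15-membered palladacycle, with the oxane ring and the (E)-alkene restricting the conformations of the chain. No stereocentre is formed here (C7 is set in step 11) and C1, C3 and C4 are remote from the reacting centres. The step needs carbonylative over direct coupling, which CO insertion being faster than transmetallation of the primary alkylborane under 1 atm CO should secure, and ring closure over oligomerisation, which slow addition to high dilution should secure.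

Step 11
Reactants: 16 (1R,3R,4S,11E)-3-acetoxy-4,15-epoxycembra-8(19),11-dien-7-one
Product: 17 (1R,3R,4S,7R,11E)-3-acetoxy-4,15-epoxycembra-8(19),11-dien-7-ol (target)
Conditions: (S)-2-methyl-CBS-oxazaborolidine (20 mol %), catecholborane, toluene, −78 °C
Reagents that add atoms: none
Why: In the Corey–Bakshi–Shibata reduction the (S)-oxazaborolidine should bind the ketone with the α-branched alkenyl arm (C8) as the large group and the C6 methylene arm as the small one and deliver hydride 1,2 to give the (7R)-allylic alcohol, the acetate and the alkenes being inert to catecholborane at −78 °C.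

Compound list
1 | (R)-(+)-α-terpineol, 2-[(1R)-4-methylcyclohex-3-en-1-yl]propan-2-ol | CC1=CC[C@@H](CC1)C(C)(C)O | starting material
2 | trimethyl({2-[(1R)-4-methylcyclohex-3-en-1-yl]propan-2-yl}oxy)silane | CC1=CC[C@@H](CC1)C(C)(C)O[Si](C)(C)C | intermediate
3 | ozonide of 2 (1,2,4-trioxolane across the former ring C=C, mixture at the two acetal carbons) | CC12CC[C@H](CC(OO1)O2)C(C)(C)O[Si](C)(C)C | intermediate (not isolated)
4 | (3R)-6-oxo-3-{2-[(trimethylsilyl)oxy]propan-2-yl}heptanal | O=CC[C@@H](CCC(C)=O)C(C)(C)O[Si](C)(C)C | intermediate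
5 | (2E,5R)-2-methyl-8-oxo-5-{2-[(trimethylsilyl)oxy]propan-2-yl}non-2-enal | O=C/C(C)=C/C[C@@H](CCC(C)=O)C(C)(C)O[Si](C)(C)C | intermediate
6 | (5R,7E)-8-methyl-5-{2-[(trimethylsilyl)oxy]propan-2-yl}deca-7,9-dien-2-one | C=C/C(C)=C/C[C@@H](CCC(C)=O)C(C)(C)O[Si](C)(C)C | intermediate
7 | diethyl (5R,7E)-8-methyl-5-{2-[(trimethylsilyl)oxy]propan-2-yl}deca-1,7,9-trien-2-yl phosphate | C=C/C(C)=C/C[C@@H](CCC(=C)OP(=O)(OCC)OCC)C(C)(C)O[Si](C)(C)C | intermediate (not isolated)
8 | (5R,7E)-8-methyl-5-{2-[(trimethylsilyl)oxy]propan-2-yl}deca-7,9-dien-1-yne | C=C/C(C)=C/C[C@@H](CCC#C)C(C)(C)O[Si](C)(C)C | intermediate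
9 | (2R,3R)-2-ethenyl-2-methyl-3-[(2R)-2-{2-[(trimethylsilyl)oxy]propan-2-yl}hex-5-yn-1-yl]oxirane | C#CCC[C@H](C[C@H]1O[C@]1(C)C=C)C(C)(C)O[Si](C)(C)C | intermediate (not isolated)
10 | (2S,3R,5R)-5-(but-3-yn-1-yl)-2-ethenyl-2,6,6-trimethyloxan-3-ol | C#CCC[C@@H]1C[C@@H](O)[C@](C)(C=C)OC1(C)C | intermediate
11 | (E)-alkenyl(dimethyl)alane from syn methyl-alumination of 10, hydroxyl as its dimethylaluminium alkoxide | C[Al](C)/C=C(\C)CC[C@@H]1C[C@@H](O[Al](C)C)[C@](C)(C=C)OC1(C)C | intermediate (not isolated)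
12 | (5E)-8-[(3R,5R,6S)-6-ethenyl-5-hydroxy-2,2,6-trimethyloxan-3-yl]-6-methyloct-5-en-2-one | CC(=O)CC/C=C(\C)CC[C@@H]1C[C@@H](O)[C@](C)(C=C)OC1(C)C | intermediate
13 | (2S,3R,5R)-2-ethenyl-2,6,6-trimethyl-5-[(3E)-3-methyl-7-oxooct-3-en-1-yl]oxan-3-yl acetate | CC(=O)CC/C=C(\C)CC[C@@H]1C[C@@H](OC(C)=O)[C@](C)(C=C)OC1(C)C | intermediate
14 | (5E)-8-[(3R,5R,6S)-5-acetoxy-6-ethenyl-2,2,6-trimethyloxan-3-yl]-6-methylocta-1,5-dien-2-yl trifluoromethanesulfonate | C=C(OS(=O)(=O)C(F)(F)F)CC/C=C(\C)CC[C@@H]1C[C@@H](OC(C)=O)[C@](C)(C=C)OC1(C)C | intermediate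
15 | B-alkyl-9-BBN from 14, boron on C6 (the former vinyl terminus) | C=C(OS(=O)(=O)C(F)(F)F)CC/C=C(\C)CC[C@@H]1C[C@@H](OC(C)=O)[C@](C)(CCB2C3CCCC2CCC3)OC1(C)C | intermediate (not isolated)
16 | (1R,3R,4S,11E)-3-acetoxy-4,15-epoxycembra-8(19),11-dien-7-one | C=C1CC/C=C(\C)CC[C@@H]2C[C@@H](OC(C)=O)[C@](C)(CCC1=O)OC2(C)C | intermediate
17 | (1R,3R,4S,7R,11E)-3-acetoxy-4,15-epoxycembra-8(19),11-dien-7-ol | C=C1CC/C=C(\C)CC[C@@H]2C[C@@H](OC(C)=O)[C@](C)(CC[C@H]1O)OC2(C)C | target

Total step count: 11. Longest linear sequence: 11 steps (the route is fully linear from compound 1).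

Steps most likely to fail

Step 10. The carbonylative ring closure may lose to direct, CO-free cross-coupling, to protodeboronation or to oligomerisation, and the exocyclic enone may isomerise into the ring under the basic conditions. The fallback replaces the cross-coupling by a polar ring closure at the same bond. Compound 14 is hydroborated with 9-BBN and oxidised with NaBO3·4H2O to the primary alcohol F1. Formylation of the enol triflate (Pd(PPh3)4, CO, Bu3SnH, THF, 50 °C) gives the hydroxy enal F2, and I2, PPh3 and imidazole give the iodo enal F3. CrCl2 with catalytic cobalt phthalocyanine (C32H16CoN8) in DMF at high dilution (Takai–Utimoto alkylchromium addition) adds C6 to the C7 aldehyde and gives the macrocyclic allylic alcohols F4 as a C7 epimer mixture. Dess–Martin oxidation brings both epimers back to the route at compound 16.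

Step 6. Face or site selectivity of the dioxirane epoxidation on the 2-methyl diene may be poor, which would erode the C3/C4 configuration before the ether closure. The fallback uses a hydroxyl-directed titanium–tartrate epoxidation instead. From compound 5, NaBH4 in EtOH at −78 °C reduces only the conjugated aldehyde to the allylic alcohol F5. Sharpless epoxidation (Ti(OiPr)4, D-(−)-diethyl tartrate, tBuOOH, 4 Å sieves, −20 °C) gives the (2R,3R)-epoxy alcohol F6. Dess–Martin oxidation gives the epoxy aldehyde F7 and Wittig methylenation gives the vinyl epoxide ketone F8. The enol phosphate sequence of step 5 then returns to the route at compound 9, which is cyclised with CSA as before.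

Step 7. In the conjugate addition stage a methyl group may be transferred in place of the alkenyl group, or the enone may polymerise. The fallback replaces the conjugate addition by a cross-coupling. The alkenylalane from compound 10 is quenched with I2 to give the (E)-alkenyl iodide F9. Negishi coupling with [2-(2-methyl-1,3-dioxolan-2-yl)ethyl]zinc bromide (PdCl2(dppf), THF) gives the dioxolane F10, and PPTS in acetone/H2O unmasks the ketone and returns to the route at compound 12.

Further compounds
F1 | step 10 | (5E)-8-[(3R,5R,6S)-5-acetoxy-6-(2-hydroxyethyl)-2,2,6-trimethyloxan-3-yl]-6-methylocta-1,5-dien-2-yl trifluoromethanesulfonate | C=C(OS(=O)(=O)C(F)(F)F)CC/C=C(\C)CC[C@@H]1C[C@@H](OC(C)=O)[C@](C)(CCO)OC1(C)C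
F2 | step 10 | (2S,3R,5R)-5-[(3E)-7-formyl-3-methylocta-3,7-dien-1-yl]-2-(2-hydroxyethyl)-2,6,6-trimethyloxan-3-yl acetate | C=C(C=O)CC/C=C(\C)CC[C@@H]1C[C@@H](OC(C)=O)[C@](C)(CCO)OC1(C)C
F3 | step 10 | (2S,3R,5R)-5-[(3E)-7-formyl-3-methylocta-3,7-dien-1-yl]-2-(2-iodoethyl)-2,6,6-trimethyloxan-3-yl acetate | C=C(C=O)CC/C=C(\C)CC[C@@H]1C[C@@H](OC(C)=O)[C@](C)(CCI)OC1(C)C
F4 | step 10 | (1R,3R,4S,11E)-3-acetoxy-4,15-epoxycembra-8(19),11-dien-7-ol as a mixture of C7 epimers | C=C1CC/C=C(\C)CC[C@@H]2C[C@@H](OC(C)=O)[C@](C)(CCC1O)OC2(C)C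
F5 | step 6 | (5R,7E)-9-hydroxy-8-methyl-5-{2-[(trimethylsilyl)oxy]propan-2-yl}non-7-en-2-one | OC/C(C)=C/C[C@@H](CCC(C)=O)C(C)(C)O[Si](C)(C)C
F6 | step 6 | (5R)-6-[(2R,3R)-3-(hydroxymethyl)-3-methyloxiran-2-yl]-5-{2-[(trimethylsilyl)oxy]propan-2-yl}hexan-2-one | CC(=O)CC[C@H](C[C@H]1O[C@]1(C)CO)C(C)(C)O[Si](C)(C)C
F7 | step 6 | epoxy aldehyde from F6 (CH2OH oxidised to CHO, same epoxide configuration) | CC(=O)CC[C@H](C[C@H]1O[C@]1(C)C=O)C(C)(C)O[Si](C)(C)C
F8 | step 6 | (5R)-6-[(2R,3R)-3-ethenyl-3-methyloxiran-2-yl]-5-{2-[(trimethylsilyl)oxy]propan-2-yl}hexan-2-one | CC(=O)CC[C@H](C[C@H]1O[C@]1(C)C=C)C(C)(C)O[Si](C)(C)C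
F9 | step 7 | (2S,3R,5R)-2-ethenyl-5-[(3E)-4-iodo-3-methylbut-3-en-1-yl]-2,6,6-trimethyloxan-3-ol | I/C=C(\C)CC[C@@H]1C[C@@H](O)[C@](C)(C=C)OC1(C)C
F10 | step 7 | (2S,3R,5R)-2-ethenyl-2,6,6-trimethyl-5-[(3E)-3-methyl-6-(2-methyl-1,3-dioxolan-2-yl)hex-3-en-1-yl]oxan-3-ol | CC1(CC/C=C(\C)CC[C@@H]2C[C@@H](O)[C@](C)(C=C)OC2(C)C)OCCO1
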